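Slowness in this flask is a race between two clocks that read the same electrophile, so dividing one rate by the other removes both c(electrophile) and time.

electrophile 0.20 M; nucleophile 0.190 M; free base 0.160 M; protic impurity 0.0600 M; time 25 min

    electrophile + nucleophile → acid set free + product (k1 = 0.051 L mol⁻¹ s⁻¹)
    nucleophile + acid set free ⇌ protonated nucleophile, settled at all times (K2 = 430 L mol⁻¹)
    acid set free + free base ⇌ salt of the base, settled at all times (K3 = 270 L mol⁻¹)
    electrophile + protic impurity → quenched substrate (k4 = 0.031 L mol⁻¹ s⁻¹)
    acid set free → by-product carried off (k5 = 4.1 × 10⁻⁴ s⁻¹)

- part of the electrophile that has reacted at 25 min
- share of the unused nucleophile that is free and not bound as protonated nucleophile, at 25 min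

**Question: what is left after that division?** The product step's constant times c(nucleophile, free), over the quenching step's constant times c(protic impurity). This is the selectivity factor S, the product formed per quenched substrate at any moment, and at the charge it comes to 5.21, which sends 16.1% of the first electrophile used to quenched substrate.

**Question: how far does that take you?** If every nucleophile became product, with quenched substrate alongside at that S, the electrophile used would be 113% of its charge, which is more than the charge, so I cap this count at 100% and commit to it as an estimate of amounts that carries no clock.

**Question: but S counted free nucleophile, and acid is being set free. What then?** That is the weak spot: at the start the nucleophile's 82 exceeds the free base's 43 as equilibrium constant times charge, so about 65.6% of the early acid binds nucleophile, and I expect S to sink. My ratio has dropped time, so I stop short of fr.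

The forecast, reasoning that the acid pool “splits between the nucleophile and the base”, gives 95.3% (94.3% to 96.2%) for c and 26% (24.5% to 27.5%) for fr, and its c lies below my cap.

The simulation gives 95.4% for c and 27.7% for fr. At 25 min the flask holds product at 71.2% and quenched substrate at 24.2% of the electrophile charged. S taken from what stands free in the flask at that time has sunk to 1.87, from 5.21 at the charge. For the neighbour charged with 0.048 M of nucleophile, S at the charge is 1.32, and that neighbour ends with quenched substrate at 29.8% of the electrophile charged, more than its product at 23.9%.

The constants come from no measurement; the result is computed.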